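The free base is the charge to be found for this flask, in which the nucleophile starts in its protonated form.

    electrophile + nucleophile → acid set free + target (k1 = 0.12 L mol⁻¹ s⁻¹)
    nucleophile + acid set free ⇌ protonated nucleophile, settled at all times (K2 = 940 L mol⁻¹)
    acid set free + free base ⇌ salt of the base, settled at all times (K3 = 1.6 × 10⁵ L mol⁻¹)
    nucleophile + target ⇌ idle adduct, settled at all times (K4 = 9.5 L mol⁻¹)
    electrophile + acid set free → side product (k5 = 0.0020 L mol⁻¹ s⁻¹)

electrophile 0.20 M; protonated nucleophile 0.300 M; time 15 min

- for target the idle adduct is counted in
- the amount of free base is what is sought; it is there from the start
- run time (flask): 15 min

* the concentration of free base at which the part of the electrophile that has reacted at 15 min is just 80%, in M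

Taken at the mean level of free nucleophile, the first step is a pseudo-first-order decay of the electrophile, and it integrates in closed form: the logarithm of starting over remaining electrophile equals the rate constant times the time times the mean free nucleophile. Leaving the side product aside, 80% reacted by 15 min therefore takes 0.0149 M as the required mean of free nucleophile. That is far below the 0.300 M of protonated nucleophile charged, so my reckoning drops it from the balance of base against acid.

Each target takes one nucleophile, and its acid takes up one more, so each costs two portions of base. For 0.160 M of target, my hand reckoning stops at 0.320 M, which counts no acid left free and no idle adduct.

The forecast differs and gives 0.282 M, lower than my figure, on the ground that the free nucleophile “does not collapse” even when the base falls short of two portions per target.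

The simulation gives 0.280 M of free base for this flask. After 1.50 min, 0.129% of the charged free base is still free and 57.8% of the electrophile is used. Set against the required mean over the whole 15 min, with the side product again left aside, that first stretch supplies, of the nucleophile's required time integral, 53.7%.

Its constants are assumed, and the outcome is calculated.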